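**Retrosynthetic overview**
- Target ⇐ global desilylation of its tetra-TIPS ether.
- The tetrahydrofuran (the only non-aromatic ring) ⇐ deoxygenative ring contraction (6 → 5, loss of one peroxide oxygen to a phosphine) of a 3,6-diaryl-4,5-bis(silyloxymethyl)-1,2-dioxane.
- The 1,2-dioxane ⇐ enantioselective head-to-head radical-cation dimerisation of two silylated sinapyl alcohol units with capture of O2; this forms the central C–C bond and fixes the two CH2O-bearing stereocentres.
- Silylated sinapyl alcohol ⇐ methyl sinapate ⇐ syringaldehyde + monomethyl malonate; syringaldehyde ⇐ p-cresol.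
- Ring order: the arenes are there from the start; the dioxane is formed first and then contracted to the oxolane.

Assumption: the sense of induction of the chiral anion in step 6 cannot be predicted, so the catalyst antipode that gives the (4R,5R) series is assigned in the first run and used.

**Step 1**
Reactants: 1 p-cresol
Product: 4 3,5-dibromo-4-hydroxybenzaldehyde, via dibromocresol 2 (not isolated), via benzal bromide 3 (not isolated)
Conditions: Br2 (2.05 equiv), o-dichlorobenzene, 35 °C; Br2 (2.1 equiv), 150–160 °C; then H2O, 100 °C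
Reagents that add atoms: bromine BrBr; water O
Why: Phenol-directed electrophilic aromatic bromination fills both ortho positions, thermal free-radical benzylic dibromination then gives the benzal bromide, and hydrolysis of the gem-dibromide releases the aldehyde; no stereocentre.

**Step 2**
Reactants: 4 3,5-dibromo-4-hydroxybenzaldehyde
Product: 5 syringaldehyde (4-hydroxy-3,5-dimethoxybenzaldehyde)
Conditions: NaOMe (5 equiv), CuCl (10 mol%), DMF/MeOH, 115 °C; aq. HCl work-up
Reagents that add atoms: sodium methoxide [Na+].[O-]C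
Why: Copper(I)-catalysed Ullmann-type methoxylation replaces both aryl bromides, and the aldehyde survives as its phenoxide-deactivated form; no stereocentre.

**Step 3**
Reactants: 5 syringaldehyde; 6 monomethyl malonate (3-methoxy-3-oxopropanoic acid)
Product: 8 methyl (E)-sinapate, via arylidene malonate half ester 7 (not isolated)
Conditions: 6 (1.5 equiv), pyridine, piperidine (10 mol%), 90 °C
Reagents that add atoms: none
Why: Knoevenagel–Doebner condensation with a malonic half ester; pyridine-promoted decarboxylation of 7 gives the thermodynamically favoured E-cinnamate, which cannot decarboxylate further.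

**Step 4**
Reactants: 8 methyl (E)-sinapate
Product: 9 sinapyl alcohol ((E)-4-(3-hydroxyprop-1-enyl)-2,6-dimethoxyphenol)
Conditions: DIBAL-H (4.2 equiv), toluene/THF, −78 → 0 °C; Rochelle salt work-up
Reagents that add atoms: none
Why: DIBAL-H 1,2-reduction of the conjugated ester (one equivalent is consumed by the phenol) gives the allylic alcohol and leaves the E-alkene untouched.

**Step 5**
Reactants: 9 sinapyl alcohol
Product: 10 bis-TIPS sinapyl alcohol ((E)-triisopropyl{3-[3,5-dimethoxy-4-(triisopropylsilyloxy)phenyl]allyloxy}silane)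
Conditions: TIPSOTf (2.4 equiv), 2,6-lutidine (3 equiv), CH2Cl2, 0 °C
Reagents that add atoms: triisopropylsilyl triflate CC(C)[Si](OS(=O)(=O)C(F)(F)F)(C(C)C)C(C)C
Why: Silyl triflate silylation of both hydroxyls; TIPS blocks phenoxyl/quinone-methide chemistry at the phenol and cation capture by the primary alcohol, keeps the arene electron-rich, and survives brief acid later.

**Step 6**
Reactants: 10 bis-TIPS sinapyl alcohol (2 equiv)
Product: 11 (3S,4R,5R,6S)-3,6-bis[3,5-dimethoxy-4-(triisopropylsilyloxy)phenyl]-4,5-bis[(triisopropylsilyloxy)methyl]-1,2-dioxane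
Conditions: O2 (1 atm), thioxanthylium photocatalyst paired with a confined chiral imidodiphosphorimidate (IDPi) anion (3 mol%), CH2Cl2/pentane, −78 °C, green LEDs
Reagents that add atoms: dioxygen O=O
Why: Proposed new method: catalytic enantioselective aerobic radical-cation dimerisation–endoperoxidation; the photo-oxidised alkene radical cation sits in a contact ion pair with the chiral anion, a second alkene attacks its β-carbon head-to-head so the C4–C5 bond forms with the trans relationship dictated by the two E-alkenes and the anion-controlled (4R,5R) sense, and the resulting benzylic radical/cation pair takes up O2 and closes to the all-equatorial dioxane (minor C3/C6 epimers do not matter because step 7 equilibrates those centres); the closest known reaction types are the racemic photocatalytic aerobic [2+2+2] endoperoxidation of electron-rich styrenes and counteranion-directed asymmetric radical-cation cycloadditions.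

**Step 7**
Reactants: 11 the (3S,4R,5R,6S)-1,2-dioxane
Product: 13 (2S,3R,4R,5S)-2,5-bis[3,5-dimethoxy-4-(triisopropylsilyloxy)phenyl]-3,4-bis[(triisopropylsilyloxy)methyl]tetrahydrofuran, via dioxaphosphorane 12 (not isolated)
Conditions: PPh3 (1.1 equiv), toluene, 0 → 60 °C; then TFA (0.5 equiv), CH2Cl2, 0 °C
Reagents that add atoms: none
Why: Phosphine-mediated deoxygenative ring contraction of a cyclic peroxide: PPh3 inserts into the O–O bond to give 12, which ionises to an alkoxide/benzylic oxyphosphonium pair and expels Ph3P=O by 5-exo closure; C3 and C4 are untouched, the benzylic centre closes through a p-oxygen-stabilised ion pair (as in Mitsunobu reactions of electron-rich benzylic alcohols) trans to its neighbour, and the TFA stage equilibrates any benzylic epimer to the all-trans isomer, the thermodynamic minimum.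

**Step 8**
Reactants: 13 the tetra-TIPS tetrahydrofuran
Product: 14 huazhongilexin ([(2S,3R,4R,5S)-2,5-bis(4-hydroxy-3,5-dimethoxyphenyl)tetrahydrofuran-3,4-diyl]dimethanol)
Conditions: TBAF (4.4 equiv), AcOH (4.4 equiv), THF, 0 °C → rt
Reagents that add atoms: none
Why: Fluoride-mediated cleavage of the four Si–O bonds, buffered with AcOH so that no phenoxide-driven quinone-methide opening of the benzylic ether occurs; the stereocentres are not touched.

**Compound list**
1 | p-cresol | Cc1ccc(O)cc1 | starting material
2 | 2,6-dibromo-4-methylphenol | Cc1cc(Br)c(O)c(Br)c1 | intermediate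
3 | 2,6-dibromo-4-(dibromomethyl)phenol | Oc1c(Br)cc(C(Br)Br)cc1Br | intermediate
4 | 3,5-dibromo-4-hydroxybenzaldehyde | O=Cc1cc(Br)c(O)c(Br)c1 | intermediate
5 | syringaldehyde | COc1cc(C=O)cc(OC)c1O | intermediate
6 | monomethyl malonate | COC(=O)CC(=O)O | starting material
7 | 3-(4-hydroxy-3,5-dimethoxyphenyl)-2-(methoxycarbonyl)prop-2-enoic acid (E/Z) | COC(=O)C(=Cc1cc(OC)c(O)c(OC)c1)C(=O)O | intermediate
8 | methyl (E)-sinapate | COC(=O)/C=C/c1cc(OC)c(O)c(OC)c1 | intermediate
9 | sinapyl alcohol | OC/C=C/c1cc(OC)c(O)c(OC)c1 | intermediate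
10 | bis-TIPS sinapyl alcohol | CC(C)[Si](OC/C=C/c1cc(OC)c(O[Si](C(C)C)(C(C)C)C(C)C)c(OC)c1)(C(C)C)C(C)C | intermediate
11 | (3S,4R,5R,6S)-3,6-bis[3,5-dimethoxy-4-(triisopropylsilyloxy)phenyl]-4,5-bis[(triisopropylsilyloxy)methyl]-1,2-dioxane | COc1cc([C@H]2OO[C@H](c3cc(OC)c(O[Si](C(C)C)(C(C)C)C(C)C)c(OC)c3)[C@@H](CO[Si](C(C)C)(C(C)C)C(C)C)[C@@H]2CO[Si](C(C)C)(C(C)C)C(C)C)cc(OC)c1O[Si](C(C)C)(C(C)C)C(C)C | intermediate
12 | (4S,5R,6R,7S)-2,2,2-triphenyl-4,7-bis[3,5-dimethoxy-4-(triisopropylsilyloxy)phenyl]-5,6-bis[(triisopropylsilyloxy)methyl]-1,3,2λ5-dioxaphosphepane | COc1cc([C@H]2OP(c4ccccc4)(c4ccccc4)(c4ccccc4)O[C@H](c3cc(OC)c(O[Si](C(C)C)(C(C)C)C(C)C)c(OC)c3)[C@@H](CO[Si](C(C)C)(C(C)C)C(C)C)[C@@H]2CO[Si](C(C)C)(C(C)C)C(C)C)cc(OC)c1O[Si](C(C)C)(C(C)C)C(C)C | intermediate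
13 | (2S,3R,4R,5S)-2,5-bis[3,5-dimethoxy-4-(triisopropylsilyloxy)phenyl]-3,4-bis[(triisopropylsilyloxy)methyl]tetrahydrofuran | COc1cc([C@H]2O[C@H](c3cc(OC)c(O[Si](C(C)C)(C(C)C)C(C)C)c(OC)c3)[C@@H](CO[Si](C(C)C)(C(C)C)C(C)C)[C@@H]2CO[Si](C(C)C)(C(C)C)C(C)C)cc(OC)c1O[Si](C(C)C)(C(C)C)C(C)C | intermediate
14 | huazhongilexin | COc1cc([C@H]2O[C@H](c3cc(OC)c(O)c(OC)c3)[C@@H](CO)[C@@H]2CO)cc(OC)c1O | target

**Step count and risks**
Total steps: 8. Longest linear sequence: 8 (1 → 14; 6 enters at step 3).

Step 6 (the proposed new step) is the most likely to fail. The risks are low enantioselectivity, diversion to the [2+2] cyclobutane, and oxidative cleavage of the alkene to the aldehyde. The fallback sets out from 10 and comes back at 11. It gives up catalyst control: 10 is dimerised and oxygenated under known achiral electron-transfer photocatalysis (2,4,6-tris(4-methoxyphenyl)pyrylium tetrafluoroborate, O2, CH2Cl2, blue LEDs). This gives racemic material, that is 11 together with its mirror image, the (3R,4S,5S,6R)-dioxane F1. The two are separated by preparative chiral SFC on an amylose phase, F1 is discarded, and 11 goes into step 7.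

Step 7 is the second risk. The oxyphosphonium intermediate can eliminate to a styrene, close with inversion to a 2,3-cis isomer, or, under the acid stage, undergo Friedel–Crafts closure to an aryltetralin. The fallback sets out from 11 and comes back at 13. It replaces the phosphine extrusion by a reduce-then-cyclise sequence known from tetrahydrofuran-lignan work. Zn dust in AcOH/THF at 0 °C cleaves the O–O bond to the (1S,2R,3R,4S)-1,4-diaryl-2,3-bis(silyloxymethyl)butane-1,4-diol F2. BF3·OEt2 (or MsCl/Et3N) in CH2Cl2 at −40 °C then effects SN1 cyclodehydration of F2 to the all-trans tetrahydrofuran 13.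

Step 1 is the third risk. The high-temperature side-chain bromination is hard to stop cleanly at the benzal bromide on laboratory scale. The fallback sets out from 1 and comes back at 5, and it moves the oxidation of the methyl group to the end. Compound 1 is brominated only on the ring (Br2, 2 equiv, AcOH, 15 °C) and 2 is isolated. Compound 2 is methoxylated (NaOMe, CuCl, DMF/MeOH, 110 °C) to 2,6-dimethoxy-4-methylphenol F3. F3 is oxidised at the benzylic position with O2, Co(OAc)2 (cat.) and NaOH in MeOH at 60 °C (base-mediated aerobic oxidation of a p-cresol via its quinone methide) to syringaldehyde 5. This bypasses 3, 4 and step 2.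

**Further compounds**
F1 | step 6 | (3R,4S,5S,6R)-3,6-bis[3,5-dimethoxy-4-(triisopropylsilyloxy)phenyl]-4,5-bis[(triisopropylsilyloxy)methyl]-1,2-dioxane | COc1cc([C@@H]2OO[C@@H](c3cc(OC)c(O[Si](C(C)C)(C(C)C)C(C)C)c(OC)c3)[C@H](CO[Si](C(C)C)(C(C)C)C(C)C)[C@H]2CO[Si](C(C)C)(C(C)C)C(C)C)cc(OC)c1O[Si](C(C)C)(C(C)C)C(C)C
F2 | step 7 | (1S,2R,3R,4S)-1,4-bis[3,5-dimethoxy-4-(triisopropylsilyloxy)phenyl]-2,3-bis[(triisopropylsilyloxy)methyl]butane-1,4-diol | COc1cc([C@@H](O)[C@@H](CO[Si](C(C)C)(C(C)C)C(C)C)[C@H](CO[Si](C(C)C)(C(C)C)C(C)C)[C@H](O)c2cc(OC)c(O[Si](C(C)C)(C(C)C)C(C)C)c(OC)c2)cc(OC)c1O[Si](C(C)C)(C(C)C)C(C)C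
F3 | step 1 | 2,6-dimethoxy-4-methylphenol | COc1cc(C)cc(OC)c1O
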